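## The problem

The target is a daucane triol diester. A cyclopentane (ring A, C1–C5) is trans-fused to a cycloheptene (ring B, C1 and C5–C10). C1 is the quaternary, methyl-bearing fusion carbon, C4 the isopropyl carbinol, C5 the fusion methine, C6 the benzoyloxy carbon, C8(Me)=C9 the alkene and C10 the angeloyloxy carbon; β is the face of the C1 methyl group. Five stereocentres (C1, C4, C5, C6, C10) and the Z geometry of the angelate have to be secured. Only C1 cannot be corrected once made, so it must carry the absolute configuration. The others can be derived from it: C5 is epimerisable next to a C6 carbonyl, C4 comes from addition to a ketone anti to C6 and to the methyl group, C10 from reduction anti to the axial methyl group followed by inversion, and C6 from hydride delivered by the C4 hydroxyl. The C4–C5–C6 segment is an aldol array, so retro-aldol cleavage and β-elimination threaten whenever one end is a carbonyl and the other carries oxygen. C6 and C10 are both secondary carbinols that must receive different acyl groups, and the C10 ester is allylic and neopentyl. The angelate isomerises to the tiglate under nucleophilic catalysis and is a Michael acceptor, so it should enter late and without acyl activation. The enabling feature is that C6 and C10 are both oxygenated and flank the C1–C5 fusion bond. Joining them turns ring B into a cyclobutane-1,2-diol fused to ring A and to a methylcyclopentane (C6–C7–C8–C9–C10), which is the (2+2) adduct of a cyclopentenone and a symmetric enediol ether, with the C8 methyl group already in place.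

## Retrosynthesis

The benzoate of 22 is cut at the acyl–O6 bond, giving diol 21, in which only the secondary 6α-hydroxyl can be acylated. The C6–H bond of 21 is traced to ketone 20. Direct inversion of a 6β-alcohol would have to activate an axial hydroxyl that is syn to the C1 methyl group, whereas in 20 the tertiary C4 hydroxyl lies cis to C6 and can deliver hydride to the β face. Ketone 20 comes from alcohol 19 and its silyl ether 18, so C6 is carried through the middle of the route as a protected carbinol.

The C10–O bond of 18 is cut next. Hydride can reach C10 only from the α face, anti to the axial methyl group, which gives the 10β-alcohol 17. The α-ester therefore has to be made by C–O bond formation from that same open face, with angelic acid as the nucleophile and inversion. This also avoids any activated angeloyl species. Alcohol 17 comes from enone 16 by 1,2-reduction.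

The C4–isopropyl bond of 16 is cut to ketone 15. This addition is placed before any ester is present and after ring B is trans-fused, because only then is the α face of C4 the open one. Ketone 15 comes from alcohol 14 and its silyl ether 13; C4 is held at the alcohol level while C6 is a ketone, which keeps a β-diketone from ever forming.

The C8=C9 double bond of 13 is traced, through the silyl enol ether 12, to the saturated C10 ketone 11. C10 can enolise only towards C9 because C1 is quaternary. C6 must already be reduced at this point; otherwise the enone would be a vinylogous β-diketone and the double bond would wander to C7=C8. Compound 11 comes from dione 10 by reduction of the C6 carbonyl, the one next to a methine and not a quaternary carbon.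

Dione 10 is the C5 epimer of 9, reached by equilibration through the C6 enolate. Reconnecting C6 to C10 in 9 gives the cis-cyclobutane-1,2-diol 8, the retron of a glycol cleavage. This cut is preferred over any C–C disconnection inside ring B because it places both ring-B oxygens and all ten ring carbons in one precursor. Diol 8 comes from triol 7 and, through alcohol 6, from ketone 5. The C4 ketone has to be reduced before the cyclobutanols are unmasked, since a free C6 hydroxyl β to that ketone would open C5–C6 by retro-aldol cleavage.

Tricycle 5 is cut at C1–C10 and C5–C6 into 3-methylcyclopent-2-en-1-one 4 and the symmetric bis(silyloxy)cyclopentene 3. The forward reaction must control only the absolute configuration at C1; the alkene is symmetric, so regiochemistry does not arise, and the cis ring fusions follow from ring strain.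

Alkene 3 is cut at its C6–C10 double bond to dimethyl 3-methylglutarate 1 and chlorotrimethylsilane 2 (acyloin condensation). Compounds 1, 2 and 4 are commercial.

## Roads not taken

Alternative 1: Ring B is cut at C7–C8 and C1–C10 and assembled by a vinylcarbenoid (4+3) annulation. The carbenoid generated from diazo ester A3 with Rh2(S-DOSP)4 cyclopropanates the vinyl group of ketal diene A2, and the cis-divinylcyclopropane rearranges (Cope) to cycloheptadiene A1.
- Merits: one catalytic enantioselective step builds ring B, the quaternary C1 and the C10 oxygen, with C10 tied to C1 by the boat transition state. The C5=C6 alkene of A1 invites hydroboration from the α face, which would install 5α-H and 6α-OH in a single syn addition.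
- Where it is better: control of C5, C6 and C10 is tighter than in the chosen plan, which equilibrates C5, inverts C10 and sets C6 last.
- Weak points: the Cope step must engage a tetrasubstituted ring alkene to create C1. C8 arrives as an ester that has to be taken down to a methyl group through an allylic system prone to transposition. A2 and A3 each need several steps, and A3 is a diazo compound.
- What the chosen plan sets against it: two commercial components, the C8 methyl group present from the start, and the complete skeleton after two steps.

Alternative 2: The C1–C5 bond is cut and C1 is reconnected to C6, so that the hydroazulene arises from a decalin. Treating the cis-decalin hydroxy mesylate A5 with KOtBu lets the angular alkoxide push the C1–C6 bond to C5 with inversion, giving the trans-fused hydroazulenone A4.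
- Merits: the shift is stereospecific, so the trans fusion does not depend on an equilibrium. C6 emerges as a ketone while C10 is a ketal, so the two ring-B carbonyls are differentiated from the outset.
- Where it is better: both points are firmer than steps 6 and 7 of the chosen plan.
- Weak points: A5 carries four stereocentres, two of them adjacent and fully substituted, and must adopt the conformer with the mesylate anti-periplanar to the migrating bond. Its enantioselective preparation would take most of a synthesis by itself. The C4 oxygen is still secondary, so the same endgame remains.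
- What the chosen plan sets against it: far fewer steps to the skeleton.

Alternative 3: The C1–CH3 and C5–C6 bonds are cut, and later C9–C10. Conjugate addition of AlMe3 to enone A7 under Cu(OTf)2 and a chiral phosphoramidite forms the quaternary C1; the aluminium enolate is trapped by iodo-enal A8 to give aldol A6. Ring B would be closed afterwards by a CrCl2/NiCl2-mediated vinyl iodide–aldehyde coupling.
- Merits: no photochemistry, so scale-up is simpler. C5 and C6 are set by C–C bond formation.
- Where it is better: scalability, and an early, kinetically defined C6.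
- Weak points: A8 is a β,γ-unsaturated aldehyde that conjugates and enolises easily. The facial selectivity of the aldol at C6 is not assured. A6 is a retro-aldol-prone β-hydroxy ketone. The seven-membered closure onto a neopentyl aldehyde leaves the C10 configuration open.
- What the chosen plan sets against it: all ten ring carbons and both ring-B oxygens are in place after two steps, and each later stereocentre is derived from C1 by a defined facial argument.

Key step: step 2

Remark: locants follow the C1–C10 numbering above for all bicyclic and tricyclic compounds; β is the face of the C1 methyl group, α the opposite face.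
Remark: compounds 5–12 are carried as mixtures of the two C8 epimers; C8 is not controlled in step 2 and becomes trigonal in step 8.
Remark: the sense of induction of the catalyst in step 2 is assumed to follow the facial model of six-membered enones; if it proves opposite, the mirror-image catalyst from (R)-diphenylprolinol is used.
Remark: the 6β configuration drawn for 11–19 is the expected one and is immaterial to the route, because C6 is re-oxidised in step 15.

## Route

Step 1
Reactants: 1 dimethyl 3-methylglutarate; 2 chlorotrimethylsilane
Product: 3 4-methyl-1,2-bis(trimethylsilyloxy)cyclopent-1-ene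
Conditions: Na (4.2 equiv), Me3SiCl (4.5 equiv), toluene, reflux
Reagents that add atoms: chlorotrimethylsilane (2), C[Si](C)(C)Cl
Why: Acyloin condensation with in situ silylation (Rühlmann variant); the chlorosilane traps methoxide and the enediolate, so Dieckmann side reactions are suppressed and the five-membered enediol bis-silyl ether forms directly; no stereocentre is created because the alkene is symmetric.

Step 2
Reactants: 4 enone 3-methylcyclopent-2-en-1-one; 3 4-methyl-1,2-bis(trimethylsilyloxy)cyclopent-1-ene
Product: 5 cis-anti-cis photoadduct 1,4-dimethyl-2,6-bis(trimethylsilyloxy)tricyclo[5.3.0.0(2,6)]decan-8-one (C4 ketone; 1β-methyl; 5β-H; 6α,10α-bis(silyloxy))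
Conditions: hν (366 nm), (S)-tetrahydro-3,3-diphenyl-1-(2,4,6-trifluorophenyl)-1H,3H-pyrrolo[1,2-c][1,3,2]oxazaborole·AlBr3 (50 mol%), 3 (5 equiv), CH2Cl2, −75 °C
Reagents that add atoms: none
Why: Proposed new method: the AlBr3-activated oxazaborolidine binds the carbonyl oxygen of 4 and shifts its absorption so that at 366 nm mainly the complex is excited; after intersystem crossing the triplet enone adds stepwise to the electron-rich alkene of 3 through a 1,4-biradical, forming C5–C6 and C1–C10. The closest known reaction types are the chiral oxazaborolidine–AlBr3-catalysed intermolecular (2+2) photocycloaddition of cyclic enones (3-methylcyclohexenone included) with simple alkenes, and the uncatalysed racemic photocycloaddition of cyclopentenones with 1,2-bis(trimethylsilyloxy)cycloalkenes; new here is the combination of a five-membered enone and an enediol bis-silyl ether under the chiral Lewis acid. The only ring formed, the cyclobutane C1–C5–C6–C10, closes by radical–radical recombination of the triplet-derived biradical after spin inversion. C1 is set by the catalyst, whose B-aryl group shields one face of the bound enone so that the alkene bonds to the Si face of the β-carbon; C5 follows because a five-membered enone can give only the cis-fused bicyclo[3.2.0]heptanone; C6 and C10 are cis to each other for the same reason and anti to ring A because the biradical closes with the two five-membered rings on opposite faces; C8 is not controlled. The step needs enantioface selectivity (catalyst), no regiocontrol (3 is symmetric) and chemoselectivity for the photoreaction over Lewis-acid-promoted Mukaiyama–Michael addition or desilylation of 3, which the low temperature, the β,β-disubstituted acceptor and the tetrasubstituted donor should suppress.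

Step 3
Reactants: 5 photoadduct
Product: 7 4α,6α,10α-triol 1,4-dimethyltricyclo[5.3.0.0(2,6)]decane-2,6,8-triol, via bis-silyl alcohol 6 (not isolated)
Conditions: NaBH4, MeOH, 0 °C; then K2CO3, rt
Reagents that add atoms: none
Why: Hydride reduction from the convex face of the bicyclo[3.2.0]heptanone (the concave face is blocked by the endo C6 silyloxy group) gives the 4α-alcohol, whose configuration is immaterial since C4 is re-oxidised in step 10; base-catalysed methanolysis then removes the tertiary trimethylsilyl ethers, which is safe only now because with the C4 ketone present a free C6 hydroxyl would open C5–C6 by de Mayo-type retro-aldol cleavage.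

Step 4
Reactants: 7 triol
Product: 8 4α-triethylsilyloxy-6α,10α-diol
Conditions: Et3SiCl (1.1 equiv), imidazole, DMF, 0 °C
Reagents that add atoms: triethylsilyl chloride, CC[Si](Cl)(CC)CC
Why: Selective silylation; the chlorosilane with imidazole reacts with the secondary C4 hydroxyl and leaves the two tertiary cyclobutanols free for cleavage; the ether prevents retro-aldol cleavage and dehydration once C6 is a ketone.

Step 5
Reactants: 8 silyloxy diol
Product: 9 cis-fused dione 4α-(triethylsilyloxy)-1β,8-dimethyl-5βH-bicyclo[5.3.0]decane-6,10-dione
Conditions: Pb(OAc)4 (1.1 equiv), CH2Cl2, 0 °C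
Reagents that add atoms: none
Why: Criegee glycol cleavage; the cis ditertiary cyclobutane-1,2-diol readily forms the cyclic lead diester and fragments with release of ring strain, cutting C6–C10 and opening ring B as the 6,10-dione; the ring fusion is still cis because C1 and C5 are untouched.

Step 6
Reactants: 9 cis-fused dione
Product: 10 trans-fused dione 4α-(triethylsilyloxy)-1β,8-dimethyl-5αH-bicyclo[5.3.0]decane-6,10-dione
Conditions: DBU (0.5 equiv), toluene, rt to 40 °C
Reagents that add atoms: none
Why: Base-mediated epimerisation through the C6 enolate under thermodynamic control; C5 is the only epimerisable centre, and the trans-fused isomer should dominate because it removes the cis-1,2 interaction on ring A between the C4 silyloxy group and the C5–C6 bond; silyloxide is a poor leaving group, so β-elimination should not compete.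

Step 7
Reactants: 10 trans-fused dione
Product: 11 6β-hydroxy-4α-(triethylsilyloxy)-1β,8-dimethyl-5αH-bicyclo[5.3.0]decan-10-one
Conditions: LiBH(s-Bu)3 (1.05 equiv), THF, −78 °C; H2O
Reagents that add atoms: none
Why: Chemoselective ketone reduction with a bulky trialkylborohydride; C6 is flanked by the C5 methine and is reached along the equatorial trajectory on the open α face, whereas C10 is neopentyl and its only methyl-free approach is the axial one that bulky hydrides avoid; the C6 alkoxide can also close transannularly onto C10 and shield it from over-reduction; α attack should give the 6β-alcohol, as with 6-oxo-5α-steroids.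

Step 8
Reactants: 11 hydroxy ketone
Product: 13 enone 6β-(tert-butyldimethylsilyloxy)-4α-(triethylsilyloxy)-1β,8-dimethyl-5αH-bicyclo[5.3.0]dec-8-en-10-one, via bis-silyl enol ether 12 (not isolated)
Conditions: t-BuMe2SiOTf (2.5 equiv), Et3N, CH2Cl2, 0 °C to rt; then Pd(OAc)2 (1.1 equiv), MeCN, 40 °C
Reagents that add atoms: tert-butyldimethylsilyl trifluoromethanesulfonate, CC(C)(C)[Si](C)(C)OS(=O)(=O)C(F)(F)F
Why: The silyl triflate with amine base protects the hindered C6 hydroxyl and converts the C10 ketone into its silyl enol ether, which can form only towards C9 because C1 is quaternary; Saegusa–Ito oxidation (β-hydride elimination from either C8 epimer, Pd(OAc)2 going to zerovalent palladium) then gives the C8=C9 enone and removes the uncontrolled C8 stereocentre.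

Step 9
Reactants: 13 enone
Product: 14 4α-hydroxy-6β-(tert-butyldimethylsilyloxy)-1β,8-dimethyl-5αH-bicyclo[5.3.0]dec-8-en-10-one
Conditions: PPTS (0.2 equiv), MeOH/CH2Cl2, 0 °C to rt
Reagents that add atoms: none
Why: Selective desilylation by acid-catalysed methanolysis; the triethylsilyl ether is cleaved much faster than the hindered secondary tert-butyldimethylsilyl ether, and the enone is inert.

Step 10
Reactants: 14 hydroxy enone
Product: 15 6β-(tert-butyldimethylsilyloxy)-1β,8-dimethyl-5αH-bicyclo[5.3.0]dec-8-ene-4,10-dione
Conditions: Dess–Martin periodinane, NaHCO3, CH2Cl2, rt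
Reagents that add atoms: none
Why: Dess–Martin oxidation under buffered, non-basic conditions gives the cyclopentanone without epimerising C5 or eliminating the β-silyloxy group.

Step 11
Reactants: 15 ene-dione
Product: 16 6β-(tert-butyldimethylsilyloxy)-4β-hydroxydauc-8-en-10-one (4α-isopropyl)
Conditions: i-PrMgCl (1.3 equiv), CeCl3 (1.5 equiv), THF, −78 °C
Reagents that add atoms: isopropylmagnesium chloride, CC(C)[Mg]Cl
Why: 1,2-Addition of an organocerium reagent (Grignard reagent with CeCl3), which suppresses enolisation and β-hydride reduction; the nucleophile enters C4 from the α face, anti to the adjacent C5–C6 bond with its β-silyloxy group and to the 1,3-related C1 methyl group, giving the 4β-hydroxy-4α-isopropyl carbinol; the C10 enone is neopentyl and conjugated and should be much slower, and no ester is present yet.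

Step 12
Reactants: 16 hydroxy enone
Product: 17 6β-(tert-butyldimethylsilyloxy)dauc-8-ene-4β,10β-diol
Conditions: NaBH4, CeCl3·7H2O, MeOH, −78 to −40 °C
Reagents that add atoms: none
Why: Luche reduction (1,2-selective); hydride attacks C10 anti to the axial C1 methyl group, from the α face, so the pseudo-equatorial 10β-alcohol is expected, as in reductions of ketones next to an angular methyl group.

Step 13
Reactants: 17 allylic alcohol
Product: 18 10α-angeloyloxy-6β-(tert-butyldimethylsilyloxy)dauc-8-en-4β-ol
Conditions: angelic acid (2 equiv), PPh3, DIAD, toluene, 0 °C to rt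
Reagents that add atoms: angelic acid ((Z)-2-methylbut-2-enoic acid), C/C=C(/C)C(=O)O
Why: Mitsunobu esterification with inversion; the carboxylate displaces the activated 10β-oxygen from the open α face, the face hydride used, giving the 10α-angelate; the acid is never turned into an acylating agent, so the Z double bond should not isomerise, and the tertiary C4 hydroxyl does not react.

Step 14
Reactants: 18 silyl ether
Product: 19 10α-angeloyloxydauc-8-ene-4β,6β-diol
Conditions: HF·pyridine, pyridine/THF, 0 °C to rt
Reagents that add atoms: none
Why: Fluoride-mediated desilylation under buffered conditions; the allylic angelate and the tertiary alcohol are spared.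

Step 15
Reactants: 19 diol
Product: 20 10α-angeloyloxy-4β-hydroxydauc-8-en-6-one
Conditions: Dess–Martin periodinane, NaHCO3, CH2Cl2, 0 °C
Reagents that add atoms: none
Why: Dess–Martin oxidation of the secondary C6 alcohol (the tertiary one is inert) under buffered conditions; base is avoided because the product is a tertiary aldol and a β,γ-unsaturated ketone.

Step 16
Reactants: 20 hydroxy ketone
Product: 21 10α-angeloyloxydauc-8-ene-4β,6α-diol
Conditions: Me4NBH(OAc)3 (5 equiv), AcOH/MeCN, −30 °C
Reagents that add atoms: none
Why: Hydroxyl-directed reduction (Evans–Saksena type); the tertiary C4 hydroxyl, cis to C6 on ring A, exchanges onto boron and delivers hydride intramolecularly to the β face of the C6 carbonyl, giving the 6α-alcohol; the reagent does not reduce carbonyl groups lacking such a hydroxyl, and the acidic medium avoids retro-aldol cleavage.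

Step 17
Reactants: 21 diol
Product: 22 target, 6α-benzoyloxy-10α-angeloyloxydauc-8-en-4β-ol
Conditions: BzCl (1.5 equiv), pyridine, CH2Cl2, 0 °C to rt
Reagents that add atoms: benzoyl chloride, O=C(Cl)c1ccccc1
Why: Acylation of the pseudo-equatorial secondary 6α-hydroxyl with the acid chloride in pyridine; the tertiary C4 hydroxyl is inert under these conditions and the angelate is untouched.

## Compound list

1 | dimethyl 3-methylglutarate | COC(=O)CC(C)CC(=O)OC | starting material
2 | chlorotrimethylsilane | C[Si](C)(C)Cl | starting material
3 | 4-methyl-1,2-bis(trimethylsilyloxy)cyclopent-1-ene | CC1CC(O[Si](C)(C)C)=C(O[Si](C)(C)C)C1 | intermediate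
4 | 3-methylcyclopent-2-en-1-one | CC1=CC(=O)CC1 | starting material
5 | cis-anti-cis photoadduct, 1,4-dimethyl-2,6-bis(trimethylsilyloxy)tricyclo[5.3.0.0(2,6)]decan-8-one (C4 ketone, 1β-Me, 5β-H, 6α,10α-bis(silyloxy); C8 epimers) | O=C1CC[C@]2(C)[C@@]3(O[Si](C)(C)C)CC(C)C[C@@]3(O[Si](C)(C)C)[C@H]12 | intermediate
6 | 4α-alcohol of 5 (bis-silyl alcohol; C8 epimers) | O[C@@H]1CC[C@]2(C)[C@@]3(O[Si](C)(C)C)CC(C)C[C@@]3(O[Si](C)(C)C)[C@H]12 | intermediate
7 | 4α,6α,10α-triol, 1,4-dimethyltricyclo[5.3.0.0(2,6)]decane-2,6,8-triol (C8 epimers) | O[C@@H]1CC[C@]2(C)[C@@]3(O)CC(C)C[C@@]3(O)[C@H]12 | intermediate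
8 | 4α-triethylsilyl ether of 7 (6α,10α-diol; C8 epimers) | CC[Si](CC)(CC)O[C@@H]1CC[C@]2(C)[C@@]3(O)CC(C)C[C@@]3(O)[C@H]12 | intermediate
9 | cis-fused 4α-(triethylsilyloxy)-1β,8-dimethyl-5βH-bicyclo[5.3.0]decane-6,10-dione (C8 epimers) | O=C1CC(C)CC(=O)[C@H]2[C@]1(C)CC[C@H]2O[Si](CC)(CC)CC | intermediate
10 | trans-fused 4α-(triethylsilyloxy)-1β,8-dimethyl-5αH-bicyclo[5.3.0]decane-6,10-dione (C8 epimers) | O=C1CC(C)CC(=O)[C@@H]2[C@]1(C)CC[C@H]2O[Si](CC)(CC)CC | intermediate
11 | 6β-hydroxy-4α-(triethylsilyloxy)-1β,8-dimethyl-5αH-bicyclo[5.3.0]decan-10-one (C8 epimers) | O=C1CC(C)C[C@@H](O)[C@@H]2[C@]1(C)CC[C@H]2O[Si](CC)(CC)CC | intermediate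
12 | 6β,10-bis(tert-butyldimethylsilyloxy)-4α-(triethylsilyloxy)-1β,8-dimethyl-5αH-bicyclo[5.3.0]dec-9-ene (C10 silyl enol ether; C8 epimers) | CC(C)(C)[Si](C)(C)OC1=CC(C)C[C@@H](O[Si](C)(C)C(C)(C)C)[C@@H]2[C@]1(C)CC[C@H]2O[Si](CC)(CC)CC | intermediate
13 | 6β-(tert-butyldimethylsilyloxy)-4α-(triethylsilyloxy)-1β,8-dimethyl-5αH-bicyclo[5.3.0]dec-8-en-10-one | O=C1C=C(C)C[C@@H](O[Si](C)(C)C(C)(C)C)[C@@H]2[C@]1(C)CC[C@H]2O[Si](CC)(CC)CC | intermediate
14 | 4α-hydroxy-6β-(tert-butyldimethylsilyloxy)-1β,8-dimethyl-5αH-bicyclo[5.3.0]dec-8-en-10-one | O=C1C=C(C)C[C@@H](O[Si](C)(C)C(C)(C)C)[C@@H]2[C@]1(C)CC[C@H]2O | intermediate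
15 | 6β-(tert-butyldimethylsilyloxy)-1β,8-dimethyl-5αH-bicyclo[5.3.0]dec-8-ene-4,10-dione | O=C1C=C(C)C[C@@H](O[Si](C)(C)C(C)(C)C)[C@@H]2[C@]1(C)CCC2=O | intermediate
16 | 6β-(tert-butyldimethylsilyloxy)-4β-hydroxydauc-8-en-10-one (4α-isopropyl, 5α-H) | O=C1C=C(C)C[C@@H](O[Si](C)(C)C(C)(C)C)[C@@H]2[C@]1(C)CC[C@@]2(O)C(C)C | intermediate
17 | 6β-(tert-butyldimethylsilyloxy)dauc-8-ene-4β,10β-diol | O[C@H]1C=C(C)C[C@@H](O[Si](C)(C)C(C)(C)C)[C@@H]2[C@]1(C)CC[C@@]2(O)C(C)C | intermediate
18 | 10α-angeloyloxy-6β-(tert-butyldimethylsilyloxy)dauc-8-en-4β-ol | C/C=C(/C)C(=O)O[C@@H]1C=C(C)C[C@@H](O[Si](C)(C)C(C)(C)C)[C@@H]2[C@]1(C)CC[C@@]2(O)C(C)C | intermediate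
19 | 10α-angeloyloxydauc-8-ene-4β,6β-diol | C/C=C(/C)C(=O)O[C@@H]1C=C(C)C[C@@H](O)[C@@H]2[C@]1(C)CC[C@@]2(O)C(C)C | intermediate
20 | 10α-angeloyloxy-4β-hydroxydauc-8-en-6-one | C/C=C(/C)C(=O)O[C@@H]1C=C(C)CC(=O)[C@@H]2[C@]1(C)CC[C@@]2(O)C(C)C | intermediate
21 | 10α-angeloyloxydauc-8-ene-4β,6α-diol | C/C=C(/C)C(=O)O[C@@H]1C=C(C)C[C@H](O)[C@@H]2[C@]1(C)CC[C@@]2(O)C(C)C | intermediate
22 | 6α-benzoyloxy-10α-angeloyloxydauc-8-en-4β-ol, (3R,3aS,4S,8R,8aS)-3-hydroxy-6,8a-dimethyl-8-{[(2Z)-2-methylbut-2-enoyl]oxy}-3-(propan-2-yl)-1,2,3,3a,4,5,8,8a-octahydroazulen-4-yl benzoate | C/C=C(/C)C(=O)O[C@@H]1C=C(C)C[C@H](OC(=O)c2ccccc2)[C@@H]2[C@]1(C)CC[C@@]2(O)C(C)C | target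

## Step count and least certain steps

Total: 17 steps. Longest linear sequence: 17 steps from 1 (enone 4 enters in step 2).

Step 2 (key step, proposed new method). Most likely failure: the Lewis acid consumes alkene 3 in the dark, by conjugate addition to the activated enone or by desilylation, before the photoreaction takes place. The second concern is weak enantioface discrimination with a five-membered enone, or a racemic background reaction of uncomplexed enone. Fallback, from 3 and 4 back to 5: irradiate without Lewis acid (350 nm, CH2Cl2, −20 °C), a known reaction for cyclopentenones and bis(silyloxy)cycloalkenes, to give the racemic photoadduct F1. The enantiomers are then separated by preparative chromatography on a chiral stationary phase, and the dextro- or laevorotatory antipode that matches 5 is carried on.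

Step 7. Most likely failure: loss of chemoselectivity, with hydride also attacking C10 or reducing both carbonyls, because the steric difference between the two ring-B ketones is smaller than assumed. Fallback, from 10 back to 13, moving the discrimination from the ketones to the alcohols. Exhaustive reduction (NaBH4, MeOH) gives the 6β,10β-diol F2. Ac2O in pyridine at 0 °C should acetylate only the equatorial 10β-hydroxyl, since the axial 6β-hydroxyl is syn to the C1 methyl group, giving the 10β-acetate F3. Silylation of C6 (t-BuMe2SiOTf, 2,6-lutidine) gives the acetate silyl ether F4. Reductive removal of the acetate (i-Bu2AlH, −78 °C) gives the 10β-alcohol F5, and Dess–Martin oxidation gives the C10 ketone F6. Enol silylation of F6 gives 12, and Pd(OAc)2 then gives 13.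

Step 11. Most likely failure: enolisation of the cyclopentanone or β-hydride reduction by the secondary organometallic instead of addition, or competing attack on the C10 enone. Fallback, from 15 back to 16: add the smaller sp2 nucleophile isopropenylmagnesium bromide with CeCl3, which has no reduction pathway, to give the isopropenyl carbinol F7. The 1,1-disubstituted alkene is then hydrogenated selectively with H2 and RhCl(PPh3)3, leaving the trisubstituted enone alkene.

Step 13. Most likely failure: slow activation of the neopentyl alcohol, followed by ionisation with allylic transposition to C8 or elimination to a diene, or attack of the weakly acidic angelic acid being too slow. If step 12 gives the 10α-alcohol instead, direct acylation replaces the inversion. Fallback, from 17 back to 18, separating inversion from acylation. Mitsunobu reaction with the more acidic 4-nitrobenzoic acid gives the 10α-(4-nitrobenzoate) F8. Methanolysis (K2CO3, MeOH) gives the 10α-alcohol F9. F9 is acylated with the mixed anhydride of angelic acid and 2,4,6-trichlorobenzoyl chloride (Et3N, toluene, 80 °C, no nucleophilic catalyst) to give 18.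

Step 16. Most likely failure: slow exchange of the hindered tertiary hydroxyl onto boron, so that reduction is sluggish or proceeds undirected from the α face and returns the 6β-alcohol; retro-aldol opening of ring A is the other concern. Fallback, from 19 directly to 22, bypassing steps 15–17: Mitsunobu reaction of the 6β-alcohol 19 with benzoic acid (PPh3, DIAD) installs the benzoate with inversion from the open α face. No new compound is involved.

## Further compounds

F1 | step 2 | racemic cis-anti-cis photoadduct (5 and its enantiomer) | O=C1CC[C@]2(C)[C@@]3(O[Si](C)(C)C)CC(C)C[C@@]3(O[Si](C)(C)C)[C@H]12.O=C1CC[C@@]2(C)[C@]3(O[Si](C)(C)C)CC(C)C[C@]3(O[Si](C)(C)C)[C@@H]12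
F2 | step 7 | 4α-(triethylsilyloxy)-1β,8-dimethyl-5αH-bicyclo[5.3.0]decane-6β,10β-diol | O[C@H]1CC(C)C[C@@H](O)[C@@H]2[C@]1(C)CC[C@H]2O[Si](CC)(CC)CC
F3 | step 7 | 10β-acetoxy-6β-hydroxy-4α-(triethylsilyloxy)-1β,8-dimethyl-5αH-bicyclo[5.3.0]decane | CC(=O)O[C@H]1CC(C)C[C@@H](O)[C@@H]2[C@]1(C)CC[C@H]2O[Si](CC)(CC)CC
F4 | step 7 | 10β-acetoxy-6β-(tert-butyldimethylsilyloxy)-4α-(triethylsilyloxy)-1β,8-dimethyl-5αH-bicyclo[5.3.0]decane | CC(=O)O[C@H]1CC(C)C[C@@H](O[Si](C)(C)C(C)(C)C)[C@@H]2[C@]1(C)CC[C@H]2O[Si](CC)(CC)CC
F5 | step 7 | 6β-(tert-butyldimethylsilyloxy)-4α-(triethylsilyloxy)-1β,8-dimethyl-5αH-bicyclo[5.3.0]decan-10β-ol | O[C@H]1CC(C)C[C@@H](O[Si](C)(C)C(C)(C)C)[C@@H]2[C@]1(C)CC[C@H]2O[Si](CC)(CC)CC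
F6 | step 7 | 6β-(tert-butyldimethylsilyloxy)-4α-(triethylsilyloxy)-1β,8-dimethyl-5αH-bicyclo[5.3.0]decan-10-one | O=C1CC(C)C[C@@H](O[Si](C)(C)C(C)(C)C)[C@@H]2[C@]1(C)CC[C@H]2O[Si](CC)(CC)CC
F7 | step 11 | 6β-(tert-butyldimethylsilyloxy)-4β-hydroxy-4α-isopropenyl-1β,8-dimethyl-5αH-bicyclo[5.3.0]dec-8-en-10-one | O=C1C=C(C)C[C@@H](O[Si](C)(C)C(C)(C)C)[C@@H]2[C@]1(C)CC[C@@]2(O)C(C)=C
F8 | step 13 | 10α-(4-nitrobenzoyloxy)-6β-(tert-butyldimethylsilyloxy)dauc-8-en-4β-ol | O=C(O[C@@H]1C=C(C)C[C@@H](O[Si](C)(C)C(C)(C)C)[C@@H]2[C@]1(C)CC[C@@]2(O)C(C)C)c1ccc(cc1)[N+](=O)[O-]
F9 | step 13 | 6β-(tert-butyldimethylsilyloxy)dauc-8-ene-4β,10α-diol | O[C@@H]1C=C(C)C[C@@H](O[Si](C)(C)C(C)(C)C)[C@@H]2[C@]1(C)CC[C@@]2(O)C(C)C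
F0 | step 16 | none | none
A1 | alternative 1 | ring-B cycloheptadiene ester (C10 silyl ether, C8 methyl ester, C4 ethylene ketal) | CC(C)(C)[Si](C)(C)O[C@@H]1C=C(C(=O)OC)CC=C2[C@]1(C)CCC23OCCO3
A2 | alternative 1 | 6-ethenyl-7-methyl-1,4-dioxaspiro[4.4]non-6-ene (ketal diene) | C=CC1=C(C)CCC12OCCO2
A3 | alternative 1 | methyl (E)-4-(tert-butyldimethylsilyloxy)-2-diazobut-3-enoate | COC(=O)C(=[N+]=[N-])/C=C/O[Si](C)(C)C(C)(C)C
A4 | alternative 2 | trans-fused hydroazulen-6-one (C10 ethylene ketal, C4 silyl ether) | O=C1CC(C)CC2(OCCO2)[C@@]3(C)CC[C@H](O[Si](C)(C)C(C)(C)C)[C@H]13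
A5 | alternative 2 | cis-decalin hydroxy mesylate (angular C6 hydroxyl, C5 mesylate, C10 ethylene ketal, C4 silyl ether) | O[C@]12CC(C)CC3(OCCO3)[C@@]1(C)CC[C@H](O[Si](C)(C)C(C)(C)C)[C@@H]2OS(C)(=O)=O
A6 | alternative 3 | trans-2,3-disubstituted cyclopentanone aldol (vinyl iodide side chain, C10 as silyloxymethyl) | I/C=C(/C)C[C@H](O)[C@@H]1[C@@](C)(CO[Si](C)(C)C(C)(C)C)CCC1=O
A7 | alternative 3 | 3-[(tert-butyldimethylsilyloxy)methyl]cyclopent-2-en-1-one | O=C1C=C(CO[Si](C)(C)C(C)(C)C)CC1
A8 | alternative 3 | (Z)-4-iodo-3-methylbut-3-enal | I/C=C(/C)CC=O
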